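Ring A is cut at C1–C2 and C4–C5 (clerodane numbering) into methyl vinyl ketone (C2, C3, C4 and the C4 methyl) and a ring-B methylenecyclohexane that already holds C8, C9 and the exocyclic C10=C1 alkene. The key step, a Lewis-acid sequential ene [3+3] annulation, exploits the fact that this alkene has a single allylic hydrogen, on C5, because C9 is quaternary: the first ene reaction forms C1–C2 and moves the alkene to C5=C10, and a carbonyl-ene closure then forms C4–C5 with the quaternary C5. Hydrogen-atom-transfer hydrogenation, dehydration and a Negishi coupling with a (Z)-iodobutenediol ester finish the target.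

Key step: step 4

Remark: atoms are named by clerodane numbering (ring fusion C5/C10; methyls C17, C18, C19, C20 on C8, C4, C5, C9; side chain C11–C16). The methyl-bearing α′-carbon of 4 and 5 (C5) and the carbinol carbon C4 of 8–12 are epimer mixtures that are destroyed in steps 4 and 8, so their SMILES carry no descriptor there.

Step 1
Reactants: 1 2-methylcyclohex-2-en-1-one
Product: 3 (2S,3R)-2-allyl-2,3-dimethylcyclohexan-1-one, via magnesium enolate 2 (not isolated)
Conditions: MeMgBr, Cu(OTf)2 (cat.), chiral NHC ligand (cat.), Et2O, −30 °C; then allyl iodide, DMPU, −30 °C → rt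
Reagents that add atoms: methylmagnesium bromide C[Mg]Br; allyl iodide C=CCI
Why: Copper-catalysed asymmetric conjugate addition of the Grignard reagent sets C8 (R) under ligand control, and the magnesium enolate is allylated anti to the new C8 methyl (conjugate addition–enolate trapping), which sets the quaternary C9 (S) with the two methyls cis.

Step 2
Reactants: 3 (2S,3R)-2-allyl-2,3-dimethylcyclohexan-1-one
Product: 4 (2S,3R,6RS)-2-allyl-2,3,6-trimethylcyclohexan-1-one
Conditions: LDA, THF, −78 °C; MeI, −78 → 0 °C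
Reagents that add atoms: iodomethane CI
Why: Kinetic enolate alkylation can only take place at the remaining α-methylene (C5), since the other α-carbon is quaternary; the new centre is left uncontrolled because it becomes sp2 in step 4.

Step 3
Reactants: 4 (2S,3R,6RS)-2-allyl-2,3,6-trimethylcyclohexan-1-one
Product: 5 (2S,3R,6RS)-2-allyl-2,3,6-trimethyl-1-methylidenecyclohexane
Conditions: Ph3PCH3Br, KOt-Bu, toluene, 90 °C
Reagents that add atoms: methylenetriphenylphosphorane C=P(c1ccccc1)(c1ccccc1)c1ccccc1 (from methyltriphenylphosphonium bromide C[P+](c1ccccc1)(c1ccccc1)c1ccccc1.[Br-] and KOt-Bu)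
Why: Wittig methylenation with a hot, salt-free ylide, the variant used for hindered ketones, turns the C10 carbonyl into the exocyclic C10=C1 alkene needed as the ene donor.

Step 4
Reactants: 5 (2S,3R,6RS)-2-allyl-2,3,6-trimethyl-1-methylidenecyclohexane; 6 methyl vinyl ketone
Product: 8 (5S,6R,8aR)-5-allyl-1,5,6,8a-tetramethyl-1,2,3,5,6,7,8,8a-octahydronaphthalen-1-ol, via ene-adduct ketone 7 (not isolated)
Conditions: Me2AlCl (2.2 equiv), CH2Cl2, −20 → 25 °C
Reagents that add atoms: none
Why: Me2AlCl-complexed methyl vinyl ketone acts as enophile: the terminal carbon C1 of the 1,1-disubstituted alkene of 5 adds to its β-carbon (C2) while the only allylic hydrogen, that on C5, is transferred, which gives the δ,ε-unsaturated ketone 7 with a tetrasubstituted C5=C10 alkene. A second, type I intramolecular carbonyl-ene (Prins-type) reaction then joins the complexed ketone carbon C4 to C5 and passes a C1 hydrogen to oxygen, which leaves the C1=C10 alkene. This is the known sequential ene annulation of alkylidenecycloalkanes with α,β-unsaturated ketones, run with an excess of a Lewis acid that also scavenges protons. Ring A closes as a six-membered ring through a chair-like transition state, 6-exo with respect to the carbonyl group and endo with respect to the C5=C10 alkene. The new quaternary centre C5 (R) should arise by approach of C4 anti to the pseudoaxial C9 methyl in the half-chair that keeps the C8 methyl equatorial, so that the C5 and C9 methyls end up cis, whereas the carbinol centre C4 is not controlled and is removed in step 8. The step needs regioselective hydrogen transfer (secured by the quaternary C9), chemoselectivity over the monosubstituted allyl alkene (too poor a donor for this Lewis-acid ene chemistry) and facial selectivity at C5, which rests on ring-B conformation alone and is the main uncertainty.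

Step 5
Reactants: 8 (5S,6R,8aR)-5-allyl-1,5,6,8a-tetramethyl-1,2,3,5,6,7,8,8a-octahydronaphthalen-1-ol
Product: 10 (5S,6R,8aR)-5-(2-hydroxyethyl)-1,5,6,8a-tetramethyl-1,2,3,5,6,7,8,8a-octahydronaphthalen-1-ol, via aldehyde 9 (not isolated)
Conditions: OsO4 (cat.), NaIO4, 2,6-lutidine, dioxane/H2O, rt; then NaBH4, MeOH, 0 °C
Reagents that add atoms: sodium periodate [Na+].[O-]I(=O)(=O)=O (oxygen, delivered through catalytic osmium tetroxide O=[Os](=O)(=O)=O)
Why: Lemieux–Johnson oxidative cleavage should take only the monosubstituted allyl alkene, because the trisubstituted C1=C10 alkene lies between two quaternary carbons, and borohydride then reduces aldehyde 9 to the C12 alcohol.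

Step 6
Reactants: 10 (5S,6R,8aR)-5-(2-hydroxyethyl)-1,5,6,8a-tetramethyl-1,2,3,5,6,7,8,8a-octahydronaphthalen-1-ol
Product: 11 (4aR,5S,6R,8aR)-5-(2-hydroxyethyl)-1,5,6,8a-tetramethyldecahydronaphthalen-1-ol
Conditions: Mn(dpm)3 (cat.), PhSiH3, t-BuOOH, i-PrOH, 22 °C
Reagents that add atoms: none
Why: Metal-hydride hydrogen-atom-transfer hydrogenation reduces hindered trisubstituted alkenes via the tertiary radical, here at C10, which should take up hydrogen on the face opposite the axial C5 and C9 methyls and so give the trans ring fusion (C10 R).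

Step 7
Reactants: 11 (4aR,5S,6R,8aR)-5-(2-hydroxyethyl)-1,5,6,8a-tetramethyldecahydronaphthalen-1-ol
Product: 12 (4aR,5S,6R,8aR)-5-(2-iodoethyl)-1,5,6,8a-tetramethyldecahydronaphthalen-1-ol
Conditions: PPh3, I2, imidazole, CH2Cl2, 0 °C → rt
Reagents that add atoms: iodine II
Why: The Appel reaction converts only the unhindered primary alcohol into the iodide, the tertiary carbinol being too hindered to form the alkoxyphosphonium ion.

Step 8
Reactants: 12 (4aR,5S,6R,8aR)-5-(2-iodoethyl)-1,5,6,8a-tetramethyldecahydronaphthalen-1-ol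
Product: 13 (1S,2R,4aR,8aR)-1-(2-iodoethyl)-1,2,4a,5-tetramethyl-1,2,3,4,4a,7,8,8a-octahydronaphthalene
Conditions: Burgess reagent, benzene, 50 °C
Reagents that add atoms: none
Why: Burgess dehydration (syn-elimination via the sulfamate ester) cannot eliminate toward the quaternary C5 and should give mainly the endocyclic trisubstituted C3=C4 alkene under neutral conditions that avoid a C4 cation and a Wagner–Meerwein methyl shift.

Step 9
Reactants: 14 but-2-yne-1,4-diol
Product: 15 4-[(tert-butyldimethylsilyl)oxy]but-2-yn-1-ol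
Conditions: NaH (1.0 equiv), THF, 0 °C → rt; TBSCl
Reagents that add atoms: tert-butyldimethylsilyl chloride CC(C)(C)[Si](C)(C)Cl
Why: Silyl ether formation through the sparingly soluble monosodium alkoxide of the symmetric diol should stop at the mono-TBS ether.

Step 10
Reactants: 15 4-[(tert-butyldimethylsilyl)oxy]but-2-yn-1-ol
Product: 17 (2Z)-4-[(tert-butyldimethylsilyl)oxy]-3-iodobut-2-en-1-ol, via cyclic vinylalanate 16 (not isolated)
Conditions: Red-Al, THF, 0 °C → rt; then I2, THF, −78 → 0 °C
Reagents that add atoms: iodine II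
Why: Hydroxyl-directed trans-hydroalumination of the propargylic alcohol places aluminium on the distal alkyne carbon in the cyclic alanate 16, and iodinolysis with retention gives the vinyl iodide with iodine cis to the CH2OH group (Z).

Step 11
Reactants: 17 (2Z)-4-[(tert-butyldimethylsilyl)oxy]-3-iodobut-2-en-1-ol; 18 docosanoyl chloride
Product: 19 (2Z)-4-[(tert-butyldimethylsilyl)oxy]-3-iodobut-2-en-1-yl docosanoate
Conditions: pyridine, DMAP (cat.), CH2Cl2, 0 °C → rt
Reagents that add atoms: none
Why: Pyridine/DMAP-mediated acylation esterifies the free primary allylic alcohol, which differentiates the two oxygens (C15 ester, C16 silyl ether) before the coupling.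

Step 12
Reactants: 13 (1S,2R,4aR,8aR)-1-(2-iodoethyl)-1,2,4a,5-tetramethyl-1,2,3,4,4a,7,8,8a-octahydronaphthalene; 19 (2Z)-4-[(tert-butyldimethylsilyl)oxy]-3-iodobut-2-en-1-yl docosanoate
Product: 22 (2E)-4-[(tert-butyldimethylsilyl)oxy]-3-{2-[(1S,2R,4aR,8aR)-1,2,4a,5-tetramethyl-1,2,3,4,4a,7,8,8a-octahydronaphthalen-1-yl]ethyl}but-2-en-1-yl docosanoate, via alkyllithium 20 (not isolated), via alkylzinc chloride 21 (not isolated)
Conditions: t-BuLi (2.1 equiv), Et2O, −78 °C; ZnCl2, THF, −78 → 0 °C; then 19, PdCl2(dppf) (cat.), THF, rt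
Reagents that add atoms: none
Why: Lithium–iodine exchange and transmetalation give the primary alkylzinc 21, which undergoes Negishi sp3–sp2 cross-coupling with the vinyl iodide with retention of alkene geometry, so that C12 ends up cis to C15 as in the target, and the organozinc tolerates the ester.

Step 13
Reactants: 22 (2E)-4-[(tert-butyldimethylsilyl)oxy]-3-{2-[(1S,2R,4aR,8aR)-1,2,4a,5-tetramethyl-1,2,3,4,4a,7,8,8a-octahydronaphthalen-1-yl]ethyl}but-2-en-1-yl docosanoate
Product: 23 (2E)-4-hydroxy-3-{2-[(1S,2R,4aR,8aR)-1,2,4a,5-tetramethyl-1,2,3,4,4a,7,8,8a-octahydronaphthalen-1-yl]ethyl}but-2-en-1-yl docosanoate (target)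
Conditions: HF·pyridine, THF/pyridine, 0 °C → rt
Reagents that add atoms: none
Why: Fluoride cleavage of the primary TBS ether leaves the ester untouched, and acyl migration is excluded because the two CH2O groups are trans on the alkene.

Compound list
1 | 2-methylcyclohex-2-en-1-one | CC1=CCCCC1=O | starting material
2 | bromomagnesium (3R)-2,3-dimethylcyclohex-1-en-1-olate | C[C@@H]1CCCC(O[Mg]Br)=C1C | intermediate
3 | (2S,3R)-2-allyl-2,3-dimethylcyclohexan-1-one | C=CC[C@@]1(C)[C@H](C)CCCC1=O | intermediate
4 | (2S,3R,6RS)-2-allyl-2,3,6-trimethylcyclohexan-1-one | C=CC[C@@]1(C)[C@H](C)CCC(C)C1=O | intermediate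
5 | (2S,3R,6RS)-2-allyl-2,3,6-trimethyl-1-methylidenecyclohexane | C=CC[C@@]1(C)[C@H](C)CCC(C)C1=C | intermediate
6 | methyl vinyl ketone (but-3-en-2-one) | CC(=O)C=C | starting material
7 | 4-[(5R,6S)-6-allyl-2,5,6-trimethylcyclohex-1-en-1-yl]butan-2-one | C=CC[C@@]1(C)[C@H](C)CCC(C)=C1CCCC(C)=O | intermediate
8 | (5S,6R,8aR)-5-allyl-1,5,6,8a-tetramethyl-1,2,3,5,6,7,8,8a-octahydronaphthalen-1-ol (C1 epimers; Δ1(10) in clerodane numbering) | C=CC[C@@]1(C)[C@H](C)CC[C@@]2(C)C(C)(O)CCC=C12 | intermediate
9 | 2-[(1S,2R,4aR)-5-hydroxy-1,2,4a,5-tetramethyl-1,2,3,4,4a,5,6,7-octahydronaphthalen-1-yl]acetaldehyde | O=CC[C@@]1(C)[C@H](C)CC[C@@]2(C)C(C)(O)CCC=C12 | intermediate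
10 | (5S,6R,8aR)-5-(2-hydroxyethyl)-1,5,6,8a-tetramethyl-1,2,3,5,6,7,8,8a-octahydronaphthalen-1-ol | OCC[C@@]1(C)[C@H](C)CC[C@@]2(C)C(C)(O)CCC=C12 | intermediate
11 | (4aR,5S,6R,8aR)-5-(2-hydroxyethyl)-1,5,6,8a-tetramethyldecahydronaphthalen-1-ol (trans-fused) | OCC[C@@]1(C)[C@H](C)CC[C@@]2(C)C(C)(O)CCC[C@H]12 | intermediate
12 | (4aR,5S,6R,8aR)-5-(2-iodoethyl)-1,5,6,8a-tetramethyldecahydronaphthalen-1-ol | ICC[C@@]1(C)[C@H](C)CC[C@@]2(C)C(C)(O)CCC[C@H]12 | intermediate
13 | (1S,2R,4aR,8aR)-1-(2-iodoethyl)-1,2,4a,5-tetramethyl-1,2,3,4,4a,7,8,8a-octahydronaphthalene | ICC[C@@]1(C)[C@H](C)CC[C@@]2(C)C(C)=CCC[C@H]12 | intermediate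
14 | but-2-yne-1,4-diol | OCC#CCO | starting material
15 | 4-[(tert-butyldimethylsilyl)oxy]but-2-yn-1-ol | OCC#CCO[Si](C)(C)C(C)(C)C | intermediate
16 | sodium cyclic vinylalanate (five-membered O–Al–C=C–C ring, two 2-methoxyethoxy ligands on Al, CH2OTBS on the Al-bearing carbon) | [Na+].COCCO[Al-]1(OCCOC)OCC=C1CO[Si](C)(C)C(C)(C)C | intermediate
17 | (2Z)-4-[(tert-butyldimethylsilyl)oxy]-3-iodobut-2-en-1-ol | OC/C=C(/CO[Si](C)(C)C(C)(C)C)I | intermediate
18 | docosanoyl chloride | CCCCCCCCCCCCCCCCCCCCCC(=O)Cl | starting material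
19 | (2Z)-4-[(tert-butyldimethylsilyl)oxy]-3-iodobut-2-en-1-yl docosanoate | CCCCCCCCCCCCCCCCCCCCCC(=O)OC/C=C(/CO[Si](C)(C)C(C)(C)C)I | intermediate
20 | {2-[(1S,2R,4aR,8aR)-1,2,4a,5-tetramethyl-1,2,3,4,4a,7,8,8a-octahydronaphthalen-1-yl]ethyl}lithium | [Li]CC[C@@]1(C)[C@H](C)CC[C@@]2(C)C(C)=CCC[C@H]12 | intermediate
21 | {2-[(1S,2R,4aR,8aR)-1,2,4a,5-tetramethyl-1,2,3,4,4a,7,8,8a-octahydronaphthalen-1-yl]ethyl}zinc chloride | Cl[Zn]CC[C@@]1(C)[C@H](C)CC[C@@]2(C)C(C)=CCC[C@H]12 | intermediate
22 | (2E)-4-[(tert-butyldimethylsilyl)oxy]-3-{2-[(1S,2R,4aR,8aR)-1,2,4a,5-tetramethyl-1,2,3,4,4a,7,8,8a-octahydronaphthalen-1-yl]ethyl}but-2-en-1-yl docosanoate | CCCCCCCCCCCCCCCCCCCCCC(=O)OC/C=C(/CO[Si](C)(C)C(C)(C)C)CC[C@@]1(C)[C@H](C)CC[C@@]2(C)C(C)=CCC[C@H]12 | intermediate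
23 | (2E)-4-hydroxy-3-{2-[(1S,2R,4aR,8aR)-1,2,4a,5-tetramethyl-1,2,3,4,4a,7,8,8a-octahydronaphthalen-1-yl]ethyl}but-2-en-1-yl docosanoate | CCCCCCCCCCCCCCCCCCCCCC(=O)OC/C=C(/CO)CC[C@@]1(C)[C@H](C)CC[C@@]2(C)C(C)=CCC[C@H]12 | target

Total step count: 13. Longest linear sequence: 10 steps (steps 1–8, 12, 13); the side-chain fragment takes steps 9–11.

Steps most likely to fail

1. Step 4 (key step). The ring-closing carbonyl-ene reaction may show poor facial selectivity at C5, because the two faces of the C5=C10 alkene differ only through the remote C9 substituents, which are similar in size; both C5 epimers may then form. The C10 cationic intermediate may also undergo a 1,2-shift before hydrogen transfer. The fallback changes the order of events, so that C5 is set first and C10, C9 and C8 are then set on a rigid decalin. It gives up the one-operation annulation, sets out from 6 and comes back at 11. Compound 6 and 2-methylcyclohexane-1,3-dione are joined by the Hajos–Parrish–Eder–Sauer–Wiechert annulation (D-proline) to give (R)-Wieland–Miescher ketone F1. MeMgBr at −78 °C should add to the saturated ketone only and give carbinol enone F2. Birch reduction (Li/NH3) with MeI trapping gives the trans-fused 9-methyl decalone F3. Its more substituted enolate (KH, THF) is alkylated with ethyl bromoacetate on the face opposite the axial C5 methyl to give keto ester F4. Wittig methylenation gives the 8(17)-alkene F5, and hydrogenation (H2, PtO2) from the less hindered face gives the 8-methyl ester F6. LiAlH4 reduces the ester to 11.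

2. Step 3. The basic ylide may deprotonate (enolise) the hindered ketone between a quaternary and a tertiary carbon instead of adding to it, so that 4 is returned. The fallback is a two-stage Peterson olefination that sets out from 4 and comes back at 5. CeCl3-mediated addition of the much less basic Me3SiCH2Li gives β-hydroxysilane F7, and KH-induced syn-elimination then gives 5.

3. Step 6. Hydrogen-atom delivery to the planar C10 radical may not discriminate the two faces well enough, which would give cis-fused decalin, or hydrogen-atom transfer to the shielded alkene may be slow. The fallback is substrate-directed homogeneous hydrogenation with a cationic iridium catalyst (Crabtree catalyst, H2, CH2Cl2); it sets out from 10, comes back at 11 and makes no new compound (F0). The primary hydroxyl of the C9 arm lies on the face opposite the two axial methyls; it should bind the metal and deliver hydrogen to that face of C1=C10.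

Further compounds
F1 | step 4 | (R)-Wieland–Miescher ketone, (8aR)-8a-methyl-3,4,8,8a-tetrahydronaphthalene-1,6(2H,7H)-dione | O=C1CC[C@@]2(C)C(=O)CCCC2=C1
F2 | step 4 | (4aR)-5-hydroxy-4a,5-dimethyl-4,4a,5,6,7,8-hexahydronaphthalen-2(3H)-one (carbinol enone) | O=C1CC[C@@]2(C)C(C)(O)CCCC2=C1
F3 | step 4 | trans-fused (4aR,8aR)-5-hydroxy-1,4a,5-trimethyloctahydronaphthalen-2(1H)-one (C1 epimers) | O=C1CC[C@@]2(C)C(C)(O)CCC[C@@H]2C1C
F4 | step 4 | ethyl 2-[(4aR,8aS)-5-hydroxy-1,4a,5-trimethyl-2-oxodecahydronaphthalen-1-yl]acetate, 1-methyl cis to the 4a-methyl | O=C1CC[C@@]2(C)C(C)(O)CCC[C@@H]2[C@@]1(C)CC(=O)OCC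
F5 | step 4 | ethyl 2-[(4aR,8aR)-5-hydroxy-1,4a,5-trimethyl-2-methylidenedecahydronaphthalen-1-yl]acetate | C=C1CC[C@@]2(C)C(C)(O)CCC[C@@H]2[C@@]1(C)CC(=O)OCC
F6 | step 4 | ethyl 2-[(4aR,8aR)-5-hydroxy-1,2,4a,5-tetramethyldecahydronaphthalen-1-yl]acetate, ring configuration as in 11 | C[C@@H]1CC[C@@]2(C)C(C)(O)CCC[C@@H]2[C@@]1(C)CC(=O)OCC
F7 | step 3 | (2S,3R)-2-allyl-2,3,6-trimethyl-1-[(trimethylsilyl)methyl]cyclohexan-1-ol | C=CC[C@@]1(C)[C@H](C)CCC(C)C1(O)C[Si](C)(C)C
F0 | step 6 | none | none
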